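**Retrosynthetic overview**
- The strategy rests on the C2 carbinol carbon of ring A, which sits isolated between the C1 and C3 methylenes. Ring A is therefore read as carbon monoxide (C2) plus the five-carbon unit C1–C10–C5–C4–C3, with C1–C10–C5 stored as a cyclopropane on ring B and C4=C3 as an acrylate.
- Ring order: ring B is bought (2-methylcyclohexane-1,3-dione, C5–C10); the cyclopropane is added by a hydroxyl-directed Simmons–Smith reaction; ring A is closed by the carbonylative [5+1] (bonds C1–C2 and C2–C3).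
- Ring A after closure: reductive methylation sets C5 and C4; the masked C2 ketone is later reduced by dissolving metal to the 2α-ol.
- Ring B: C9 ketone, then 8-methyl-9-allyl-8-en-7-one (Saegusa–Ito, allyl addition, oxidative transposition), Li/NH3 with enol triflate trapping (C9), 7-ene, 7α,8α-epoxide, 7α-ol/8(17)-ene.
- Side chain: ozonolysis of the allyl group, C12 iodide, Negishi coupling (C12–C13) with a (Z)-3-iodobut-2-enyl ether; acetylation and desilylation last.

Key step: step 7

Remark: locants follow labdane numbering (C17 on C8, C18 α and C19 β on C4, C20 on C10; α is the face opposite C20); TBS = tert-butyldimethylsilyl, TES = triethylsilyl, TIPS = triisopropylsilyl.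
Remark: 10 is assumed to rest as the C4=C5 isomer (a C3=C4 isomer would converge to the same ketal 11), and 19 and 22 are carried as epimer mixtures at C8 and C9, centres that become trigonal in the following step.

Step 1
Reactants: 1 2-methylcyclohexane-1,3-dione
Product: 2 2-methyl-3-oxocyclohex-1-en-1-yl trifluoromethanesulfonate
Conditions: Tf2O, pyridine, CH2Cl2, −78 to 0 °C
Reagents that add atoms: trifluoromethanesulfonic anhydride O=S(=O)(OS(=O)(=O)C(F)(F)F)C(F)(F)F
Why: O-sulfonylation of the enol of the symmetrical 1,3-dione gives the vinylogous acyl triflate (enol triflate formation).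

Step 2
Reactants: 3 methyl propiolate
Product: 4 methyl 2-(tributylstannyl)acrylate
Conditions: Bu3SnH, Pd(PPh3)4 (2 mol%), THF, 0 °C to rt
Reagents that add atoms: tributyltin hydride CCCC[SnH](CCCC)CCCC
Why: palladium-catalysed syn-hydrostannation of an alkynoate places tin on the α-carbon.

Step 3
Reactants: 2 2-methyl-3-oxocyclohex-1-en-1-yl trifluoromethanesulfonate; 4 methyl 2-(tributylstannyl)acrylate
Product: 5 methyl 2-(2-methyl-3-oxocyclohex-1-en-1-yl)acrylate
Conditions: Pd(PPh3)4 (5 mol%), CuI (10 mol%), CsF (2 equiv), DMF, 45 °C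
Reagents that add atoms: none
Why: Stille coupling of an activated β-triflyloxy enone with a vinylstannane, with copper and fluoride acceleration for the hindered α-stannyl acrylate.

Step 4
Reactants: 5 methyl 2-(2-methyl-3-oxocyclohex-1-en-1-yl)acrylate
Product: 6 methyl 2-[(3R)-3-hydroxy-2-methylcyclohex-1-en-1-yl]acrylate
Conditions: (S)-2-methyl-CBS-oxazaborolidine (20 mol%), catecholborane, toluene, −78 °C
Reagents that add atoms: none
Why: Corey–Bakshi–Shibata reduction in which the α-substituted alkenyl side acts as the large group, so the (S)-catalyst should give the (R)-carbinol, a relay centre (later C9) that directs step 5.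

Step 5
Reactants: 6 methyl 2-[(3R)-3-hydroxy-2-methylcyclohex-1-en-1-yl]acrylate; 7 diiodomethane
Product: 8 methyl 2-(5-hydroxy-6-methylbicyclo[4.1.0]heptan-1-yl)acrylate with the cyclopropane methylene cis to the hydroxyl (labdane: C1 methylene and 9-OH α, C20 methyl and the C5 acrylate β)
Conditions: Et2Zn (2.5 equiv), CH2Cl2, 0 °C to rt
Reagents that add atoms: none
Why: hydroxyl-directed Simmons–Smith cyclopropanation in which the zinc alkoxide delivers the carbenoid to the adjacent tetrasubstituted alkene on the face of the oxygen, setting C10 and C5, while the electron-poor acrylate alkene is inert to the electrophilic carbenoid.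

Step 6
Reactants: 8 cyclopropyl carbinol
Product: 9 TBS ether of 8 (the bicyclo[4.1.0]heptyl acrylate, 9α-OTBS)
Conditions: TBSOTf, 2,6-lutidine, CH2Cl2, −78 to 0 °C
Reagents that add atoms: tert-butyldimethylsilyl trifluoromethanesulfonate CC(C)(C)[Si](C)(C)OS(=O)(=O)C(F)(F)F
Why: silylation of the hindered cyclopropylcarbinol with a silyl triflate and a non-nucleophilic base gives a robust ether that keeps the hydroxyl from steering the metal in step 7.

Step 7
Reactants: 9 bicyclo[4.1.0]heptyl acrylate TBS ether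
Product: 10 methyl 9α-(TBS-oxy)-10β-methyl-2-oxo-octal-4-ene-4-carboxylate (C4=C5; the 2-oxo-octalin unsaturated ester)
Conditions: [Rh(cod)Cl]2 (2.5 mol%), Ph2P(CH2)3PPh2 (5 mol%), AgOTf (5 mol%), CO (0.2 atm in N2), 1,2-dichloroethane, 80 °C
Reagents that add atoms: carbon monoxide [C-]#[O+]
Why: Carbonylative [5+1] cycloaddition of a vinylcyclopropane, the known rhodium-, iron- or cobalt-mediated route to cyclohexenones: cationic monovalent rhodium binds the acrylate alkene, adds oxidatively into the adjacent C1–C5 cyclopropane bond to give a σ-alkyl (C1)/π-allyl (C5–C4–C3) trivalent rhodacycle, CO inserts into the Rh–C1 bond and reductive elimination joins the acyl carbon C2 to the allyl terminus C3. Ring A is thus closed as a six-membered ring by C–C reductive elimination from a seven-membered acyl rhodacycle, forming C1–C2 and C2–C3 and driven by release of cyclopropane strain. No stereocentre is created, and C10, set in step 5, is untouched because the C1–C10 and C5–C10 bonds stay intact. The step needs cleavage of C1–C5 and not of C5–C10, which is secured because the methylene terminus is the less hindered site and the alternative would put rhodium on the fully substituted C10 next to the silyloxy-bearing C9. Because C10 is quaternary the Rh–C1 alkyl has no β-hydrogen, so β-hydride elimination to dienes cannot compete with CO insertion. The alkene should rest at C4=C5, tetrasubstituted and conjugated with the ester.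

Step 8
Reactants: 10 keto enoate
Product: 11 2,2-ethylenedioxy ketal of 10
Conditions: Me3SiOCH2CH2OSiMe3, TMSOTf (5 mol%), CH2Cl2, −78 to −20 °C; pyridine quench
Reagents that add atoms: 1,2-bis(trimethylsilyloxy)ethane C[Si](C)(C)OCCO[Si](C)(C)C
Why: aprotic low-temperature ketalisation masks the C2 ketone, whose acidic C3 hydrogens would otherwise quench the dissolving-metal step, and leaves the silyl ether and the ester-conjugated alkene in place.

Step 9
Reactants: 11 ketal enoate
Product: 13 methyl 9α-(TBS-oxy)-2,2-ethylenedioxy-4α,10β-dimethyl-5α-decalin-4β-carboxylate, via lithium ester enolate 12 (not isolated)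
Conditions: Li (2.5 equiv), NH3(l)/THF, t-BuOH (1.0 equiv), −78 °C; isoprene; then MeI (excess), −78 to −33 °C
Reagents that add atoms: iodomethane CI; lithium [Li] (counter-ion of 12 only)
Why: dissolving-metal reductive alkylation of the unsaturated ester, in which axial protonation of the C5 carbanion anti to C20 should give the trans fusion (5α-H) and the ester enolate is methylated on the equatorial α face, away from C20 and the axial ketal oxygen, so that the ester ends axial (C19, β) and the new methyl equatorial (C18, α).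

Step 10
Reactants: 13 saturated ester
Product: 14 [9α-(TBS-oxy)-2,2-ethylenedioxy-4α,10β-dimethyl-5α-decalin-4β-yl]methanol (19-ol)
Conditions: LiAlH4, THF, 0 °C to reflux
Reagents that add atoms: none
Why: LiAlH4 reduction of the hindered neopentyl-type ester to the primary alcohol, with ketal and silyl ether inert to hydride.

Step 11
Reactants: 14 19-ol
Product: 15 2,2-ethylenedioxy-4β-(hydroxymethyl)-4α,10β-dimethyl-5α-decalin-9α-ol
Conditions: Bu4NF, THF, 60 °C
Reagents that add atoms: none
Why: fluoride cleavage of the silyl ether frees the C9 hydroxyl for oxidation.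

Step 12
Reactants: 15 diol
Product: 16 19-(TBS-oxy)-2,2-ethylenedioxy-4α,10β-dimethyl-5α-decalin-9α-ol
Conditions: TBSCl (1.1 equiv), imidazole, DMF, 0 °C
Reagents that add atoms: tert-butyldimethylsilyl chloride CC(C)(C)[Si](C)(C)Cl
Why: the primary C19 hydroxyl is silylated selectively because the C9 hydroxyl is axial, secondary and flanked by the quaternary C10.

Step 13
Reactants: 16 9α-ol
Product: 17 19-(TBS-oxy)-2,2-ethylenedioxy-4α,10β-dimethyl-5α-decalin-9-one
Conditions: Dess–Martin periodinane, NaHCO3, CH2Cl2, rt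
Reagents that add atoms: none
Why: Dess–Martin oxidation of the secondary alcohol gives the C9 ketone under buffered conditions that spare ketal and silyl ether.

Step 14
Reactants: 17 C9 ketone
Product: 19 8-methyl derivative of 17 (C8 epimers), via lithium enolate 18 (not isolated)
Conditions: LiN(iPr)2, THF, −78 °C; then MeI, −78 to 0 °C
Reagents that add atoms: iodomethane CI; lithium diisopropylamide CC(C)[N-]C(C)C.[Li+] (lithium of 18 only)
Why: enolate alkylation that is regiospecific because the ketone can enolise only toward C8 (C10 is quaternary), which installs C17.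

Step 15
Reactants: 19 8-methyl ketone
Product: 21 19-(TBS-oxy)-2,2-ethylenedioxy-4α,8,10β-trimethyl-5α-octal-7-en-9-one, via silyl enol ether 20 (not isolated)
Conditions: TMSOTf, Et3N, CH2Cl2, 0 °C; then Pd(OAc)2 (1.1 equiv), MeCN, rt
Reagents that add atoms: trimethylsilyl trifluoromethanesulfonate C[Si](C)(C)OS(=O)(=O)C(F)(F)F (silicon carried by 20 only)
Why: Saegusa–Ito oxidation in which the only possible silyl enol ether (C8=C9) is converted by Pd(OAc)2, through an oxa-π-allyl palladium species and β-hydride elimination of a C7 hydrogen, into the 7-en-9-one.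

Step 16
Reactants: 21 7-en-9-one
Product: 22 19-(TBS-oxy)-2,2-ethylenedioxy-14,15,16-trinorlabda-7,12-dien-9-ol (C9 epimers)
Conditions: CH2=CHCH2MgBr, THF, −78 °C
Reagents that add atoms: allylmagnesium bromide C=CC[Mg]Br
Why: 1,2-addition of the allyl Grignard reagent to the hindered enone carbonyl (six-membered allyl-transfer transition state, no conjugate addition) puts C11–C13 on C9.

Step 17
Reactants: 22 tertiary allylic alcohol
Product: 23 19-(TBS-oxy)-2,2-ethylenedioxy-14,15,16-trinorlabda-8,12-dien-7-one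
Conditions: pyridinium chlorochromate [C5H5NH][CrO3Cl], Celite, CH2Cl2, rt
Reagents that add atoms: pyridinium chlorochromate [O-][Cr](=O)(=O)Cl.c1cc[nH+]cc1
Why: Babler–Dauben oxidative transposition in which the tertiary allylic chromate ester undergoes a [3,3] shift that delivers a chromium-bound oxygen to C7 and is oxidised there, giving the 8-en-7-one with the allyl group on the β-carbon C9.

Step 18
Reactants: 23 8-en-7-one
Product: 25 19-(TBS-oxy)-2,2-ethylenedioxy-14,15,16-trinorlabda-7,12-dien-7-yl trifluoromethanesulfonate (9α-H), via lithium enolate 24 (not isolated)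
Conditions: Li (2.2 equiv), NH3(l)/THF, t-BuOH (1.0 equiv), −78 °C; isoprene; NH3 removed; then PhNTf2, THF, −78 to 0 °C
Reagents that add atoms: N-phenylbis(trifluoromethanesulfonimide) O=S(=O)(N(c1ccccc1)S(=O)(=O)C(F)(F)F)C(F)(F)F; lithium [Li] (counter-ion of 24 only)
Why: dissolving-metal enone reduction with one equivalent of proton donor protonates the C9 carbanion axially from the α face (9α-H, side chain β) and leaves the regiodefined C7–C8 enolate, which is trapped as the enol triflate (reductive triflation).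

Step 19
Reactants: 25 enol triflate
Product: 26 19-(TBS-oxy)-2,2-ethylenedioxy-14,15,16-trinorlabda-7,12-diene
Conditions: Pd(OAc)2 (5 mol%), PPh3 (10 mol%), n-Bu3N, HCO2H, DMF, 60 °C
Reagents that add atoms: none
Why: palladium-catalysed formate reduction of the enol triflate replaces the triflate by hydrogen and fixes the ring alkene at C7=C8.

Step 20
Reactants: 26 ketal diene
Product: 27 19-(TBS-oxy)-14,15,16-trinorlabda-7,12-dien-2-one
Conditions: pyridinium p-toluenesulfonate, acetone/H2O (10:1), 55 °C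
Reagents that add atoms: water O
Why: mild acid-catalysed ketal hydrolysis unmasks the C2 ketone without cleaving the hindered neopentyl silyl ether or moving the trisubstituted alkene.

Step 21
Reactants: 27 C2 ketone
Product: 28 19-(TBS-oxy)-14,15,16-trinorlabda-7,12-dien-2α-ol
Conditions: Li (4 equiv), NH3(l)/THF, MeOH (3 equiv), −78 °C; NH4Cl
Reagents that add atoms: none
Why: dissolving-metal ketone reduction gives the thermodynamically favoured equatorial 2α-ol, because an axial 2β-oxygen would be syn-diaxial to both C20 and the C19 CH2O group (hydride reagents would attack from the α face and give the wrong epimer).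

Step 22
Reactants: 28 2α-ol
Product: 29 19-(TBS-oxy)-2α-(TIPS-oxy)-14,15,16-trinorlabda-7,12-diene
Conditions: iPr3SiOTf, 2,6-lutidine, CH2Cl2, 0 °C
Reagents that add atoms: triisopropylsilyl trifluoromethanesulfonate CC(C)[Si](C(C)C)(C(C)C)OS(=O)(=O)C(F)(F)F
Why: silylation of the only free hydroxyl gives a TIPS ether that outlasts the later TES and TBS removals.

Step 23
Reactants: 29 diene
Product: 30 7α,8α-epoxy-19-(TBS-oxy)-2α-(TIPS-oxy)-14,15,16-trinorlabd-12-ene
Conditions: mCPBA (1.05 equiv), NaHCO3, CH2Cl2, 0 °C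
Reagents that add atoms: 3-chloroperbenzoic acid OOC(=O)c1cccc(Cl)c1
Why: Prilezhaev epoxidation in which the trisubstituted C7=C8 alkene reacts much faster than the monosubstituted allyl alkene and the peracid approaches from the α face, opposite the axial C20 methyl and the 9β side chain.

Step 24
Reactants: 30 epoxy alkene
Product: 32 7α,8α-epoxy-19-(TBS-oxy)-2α-(TIPS-oxy)-13,14,15,16-tetranorlabdan-12-ol, via aldehyde 31 (not isolated)
Conditions: O3, CH2Cl2/MeOH (4:1), −78 °C; then NaBH4, −78 to 0 °C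
Reagents that add atoms: ozone [O-][O+]=O
Why: ozonolysis of the only remaining alkene with in situ borohydride reduction gives the C12 primary alcohol, the epoxide and silyl ethers being inert to ozone and NaBH4.

Step 25
Reactants: 32 epoxy alcohol
Product: 33 19-(TBS-oxy)-2α-(TIPS-oxy)-13,14,15,16-tetranorlabd-8(17)-ene-7α,12-diol
Conditions: LiNEt2 (6 equiv, from Et2NH and n-BuLi), Et2O/hexane, 0 °C to reflux
Reagents that add atoms: none
Why: base-promoted epoxide to allylic alcohol isomerisation (syn-elimination) in which the lithium amide bound to the α-epoxide removes a hydrogen of the C17 methyl in preference to the tertiary C9–H, breaking the C8–O bond and keeping the C7–O bond, so the 7α configuration is retained and the 8(17)-methylene appears.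

Step 26
Reactants: 33 diol
Product: 34 12-iodo-19-(TBS-oxy)-2α-(TIPS-oxy)-13,14,15,16-tetranorlabd-8(17)-en-7α-ol
Conditions: I2, PPh3, imidazole (1.05 equiv each of I2 and PPh3), CH2Cl2, −20 to 0 °C
Reagents that add atoms: iodine II
Why: Appel-type iodination converts the unhindered primary C12 alcohol much faster than the axial, secondary C7 allylic alcohol at low temperature.

Step 27
Reactants: 34 iodo alcohol
Product: 35 12-iodo-7α-(TES-oxy)-19-(TBS-oxy)-2α-(TIPS-oxy)-13,14,15,16-tetranorlabd-8(17)-ene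
Conditions: Et3SiOTf, 2,6-lutidine, CH2Cl2, −78 °C
Reagents that add atoms: triethylsilyl trifluoromethanesulfonate CC[Si](CC)(CC)OS(=O)(=O)C(F)(F)F
Why: silylation protects the allylic C7 hydroxyl as a labile TES ether so that neither a free hydroxyl nor an ionisable allylic ester is present during organozinc formation and palladium catalysis.

Step 28
Reactants: 36 but-2-yn-1-ol
Product: 38 (Z)-3-iodobut-2-en-1-ol, via alkenylaluminate 37 (not isolated)
Conditions: NaAlH2(OCH2CH2OMe)2, Et2O, 0 °C to rt; EtOAc; then I2, THF, −78 °C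
Reagents that add atoms: iodine II; sodium bis(2-methoxyethoxy)aluminium dihydride COCCO[AlH2-]OCCOC.[Na+] (aluminium, sodium and alkoxide ligands of 37 only)
Why: trans-hydroalumination of the propargylic alcohol through the alkoxyaluminate places aluminium on C3 cis to the CH2O group, and iodinolysis with retention gives the (Z)-vinyl iodide.

Step 29
Reactants: 38 (Z)-3-iodobut-2-en-1-ol
Product: 39 (Z)-tert-butyl[(3-iodobut-2-en-1-yl)oxy]dimethylsilane
Conditions: TBSCl, imidazole, CH2Cl2, 0 °C to rt
Reagents that add atoms: tert-butyldimethylsilyl chloride CC(C)(C)[Si](C)(C)Cl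
Why: standard silylation of the primary allylic alcohol.

Step 30
Reactants: 35 C12 iodide; 39 (Z)-vinyl iodide TBS ether
Product: 41 (13Z)-15,19-bis(TBS-oxy)-7α-(TES-oxy)-2α-(TIPS-oxy)labda-8(17),13-diene, via alkylzinc iodide 40 (not isolated)
Conditions: Zn dust (activated with BrCH2CH2Br and Me3SiCl), LiCl, THF, 40 °C; then 39, Pd(PPh3)4 (5 mol%), THF, rt
Reagents that add atoms: zinc [Zn] (in 40 only)
Why: Negishi coupling in which zinc inserts into the primary iodide and zerovalent palladium joins the alkylzinc to the vinyl iodide with retention of alkene geometry, forming C12–C13 and the 13Z side chain.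

Step 31
Reactants: 41 tetrasilyl ether
Product: 42 (13Z)-2α-(TIPS-oxy)labda-8(17),13-diene-7α,15,19-triol
Conditions: HF·pyridine, pyridine, THF, 0 °C to rt
Reagents that add atoms: none
Why: buffered HF·pyridine removes the TES ether and both primary TBS ethers, while the more robust secondary TIPS ether at C2 should survive.

Step 32
Reactants: 42 triol
Product: 43 (13Z)-2α-(TIPS-oxy)labda-8(17),13-diene-7α,15,19-triyl triacetate
Conditions: Ac2O, Et3N, DMAP (cat.), CH2Cl2, rt
Reagents that add atoms: acetic anhydride CC(=O)OC(C)=O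
Why: exhaustive acetylation of the three free hydroxyls (C7, C15, C19) under nucleophilic catalysis while C2 stays silylated.

Step 33
Reactants: 43 triacetate TIPS ether
Product: 44 (13Z)-2α-hydroxylabda-8(17),13-diene-7α,15,19-triyl triacetate (CNP0139627.2)
Conditions: Bu4NF, AcOH (1:1), THF, rt
Reagents that add atoms: none
Why: acetic acid-buffered fluoride removes the TIPS ether without acyl cleavage or migration and gives the target.

**Compound list**
1 | 2-methylcyclohexane-1,3-dione | CC1C(=O)CCCC1=O | starting material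
2 | 2-methyl-3-oxocyclohex-1-en-1-yl trifluoromethanesulfonate | CC1=C(OS(=O)(=O)C(F)(F)F)CCCC1=O | intermediate
3 | methyl propiolate | C#CC(=O)OC | starting material
4 | methyl 2-(tributylstannyl)acrylate | C=C(C(=O)OC)[Sn](CCCC)(CCCC)CCCC | intermediate
5 | methyl 2-(2-methyl-3-oxocyclohex-1-en-1-yl)acrylate | COC(=O)C(=C)C1=C(C)C(=O)CCC1 | intermediate
6 | methyl 2-[(3R)-3-hydroxy-2-methylcyclohex-1-en-1-yl]acrylate | COC(=O)C(=C)C1=C(C)[C@H](O)CCC1 | intermediate
7 | diiodomethane | ICI | starting material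
8 | methyl 2-(5-hydroxy-6-methylbicyclo[4.1.0]heptan-1-yl)acrylate, methylene cis to OH (9α-OH, C20 β) | COC(=O)C(=C)[C@@]12C[C@]1(C)[C@H](O)CCC2 | intermediate
9 | TBS ether of 8 (bicyclo[4.1.0]heptyl acrylate) | COC(=O)C(=C)[C@@]12C[C@]1(C)[C@H](O[Si](C)(C)C(C)(C)C)CCC2 | intermediate
10 | methyl 9α-(TBS-oxy)-10β-methyl-2-oxo-octal-4-ene-4-carboxylate | COC(=O)C1=C2CCC[C@@H](O[Si](C)(C)C(C)(C)C)[C@@]2(C)CC(=O)C1 | intermediate
11 | 2,2-ethylenedioxy ketal of 10 | COC(=O)C1=C2CCC[C@@H](O[Si](C)(C)C(C)(C)C)[C@@]2(C)CC3(OCCO3)C1 | intermediate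
12 | lithium ester enolate (5α-H) from 11 | C1CC[C@H]2C(=C([O-])OC)CC3(OCCO3)C[C@]2(C)[C@@H]1O[Si](C)(C)C(C)(C)C.[Li+] | intermediate
13 | methyl 9α-(TBS-oxy)-2,2-ethylenedioxy-4α,10β-dimethyl-5α-decalin-4β-carboxylate | C1CC[C@H]2[C@@](C)(C(=O)OC)CC3(OCCO3)C[C@]2(C)[C@@H]1O[Si](C)(C)C(C)(C)C | intermediate
14 | [9α-(TBS-oxy)-2,2-ethylenedioxy-4α,10β-dimethyl-5α-decalin-4β-yl]methanol | C1CC[C@H]2[C@@](C)(CO)CC3(OCCO3)C[C@]2(C)[C@@H]1O[Si](C)(C)C(C)(C)C | intermediate
15 | 2,2-ethylenedioxy-4β-(hydroxymethyl)-4α,10β-dimethyl-5α-decalin-9α-ol | C1CC[C@H]2[C@@](C)(CO)CC3(OCCO3)C[C@]2(C)[C@@H]1O | intermediate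
16 | 19-(TBS-oxy)-2,2-ethylenedioxy-4α,10β-dimethyl-5α-decalin-9α-ol | C1CC[C@H]2[C@@](C)(CO[Si](C)(C)C(C)(C)C)CC3(OCCO3)C[C@]2(C)[C@@H]1O | intermediate
17 | 19-(TBS-oxy)-2,2-ethylenedioxy-4α,10β-dimethyl-5α-decalin-9-one | C1CC[C@H]2[C@@](C)(CO[Si](C)(C)C(C)(C)C)CC3(OCCO3)C[C@]2(C)C1=O | intermediate
18 | lithium C8–C9 enolate of 17 | C=1CC[C@H]2[C@@](C)(CO[Si](C)(C)C(C)(C)C)CC3(OCCO3)C[C@]2(C)C=1[O-].[Li+] | intermediate
19 | 8-methyl derivative of 17 (C8 epimers) | CC1CC[C@H]2[C@@](C)(CO[Si](C)(C)C(C)(C)C)CC3(OCCO3)C[C@]2(C)C1=O | intermediate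
20 | 9-(trimethylsilyloxy)-8-ene silyl enol ether of 19 | CC=1CC[C@H]2[C@@](C)(CO[Si](C)(C)C(C)(C)C)CC3(OCCO3)C[C@]2(C)C=1O[Si](C)(C)C | intermediate
21 | 19-(TBS-oxy)-2,2-ethylenedioxy-4α,8,10β-trimethyl-5α-octal-7-en-9-one | CC1=CC[C@H]2[C@@](C)(CO[Si](C)(C)C(C)(C)C)CC3(OCCO3)C[C@]2(C)C1=O | intermediate
22 | 19-(TBS-oxy)-2,2-ethylenedioxy-14,15,16-trinorlabda-7,12-dien-9-ol (C9 epimers) | CC1=CC[C@H]2[C@@](C)(CO[Si](C)(C)C(C)(C)C)CC3(OCCO3)C[C@]2(C)C1(O)CC=C | intermediate
23 | 19-(TBS-oxy)-2,2-ethylenedioxy-14,15,16-trinorlabda-8,12-dien-7-one | CC=1C(=O)C[C@H]2[C@@](C)(CO[Si](C)(C)C(C)(C)C)CC3(OCCO3)C[C@]2(C)C=1CC=C | intermediate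
24 | lithium C7–C8 enolate (9α-H) from 23 | CC1=C([O-])C[C@H]2[C@@](C)(CO[Si](C)(C)C(C)(C)C)CC3(OCCO3)C[C@]2(C)[C@H]1CC=C.[Li+] | intermediate
25 | 19-(TBS-oxy)-2,2-ethylenedioxy-14,15,16-trinorlabda-7,12-dien-7-yl trifluoromethanesulfonate | CC1=C(OS(=O)(=O)C(F)(F)F)C[C@H]2[C@@](C)(CO[Si](C)(C)C(C)(C)C)CC3(OCCO3)C[C@]2(C)[C@H]1CC=C | intermediate
26 | 19-(TBS-oxy)-2,2-ethylenedioxy-14,15,16-trinorlabda-7,12-diene | CC1=CC[C@H]2[C@@](C)(CO[Si](C)(C)C(C)(C)C)CC3(OCCO3)C[C@]2(C)[C@H]1CC=C | intermediate
27 | 19-(TBS-oxy)-14,15,16-trinorlabda-7,12-dien-2-one | CC1=CC[C@H]2[C@@](C)(CO[Si](C)(C)C(C)(C)C)CC(=O)C[C@]2(C)[C@H]1CC=C | intermediate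
28 | 19-(TBS-oxy)-14,15,16-trinorlabda-7,12-dien-2α-ol | CC1=CC[C@H]2[C@@](C)(CO[Si](C)(C)C(C)(C)C)C[C@H](O)C[C@]2(C)[C@H]1CC=C | intermediate
29 | 19-(TBS-oxy)-2α-(TIPS-oxy)-14,15,16-trinorlabda-7,12-diene | CC1=CC[C@H]2[C@@](C)(CO[Si](C)(C)C(C)(C)C)C[C@H](O[Si](C(C)C)(C(C)C)C(C)C)C[C@]2(C)[C@H]1CC=C | intermediate
30 | 7α,8α-epoxy-19-(TBS-oxy)-2α-(TIPS-oxy)-14,15,16-trinorlabd-12-ene | C[C@]12O[C@@H]2C[C@H]3[C@@](C)(CO[Si](C)(C)C(C)(C)C)C[C@H](O[Si](C(C)C)(C(C)C)C(C)C)C[C@]3(C)[C@H]1CC=C | intermediate
31 | 7α,8α-epoxy-19-(TBS-oxy)-2α-(TIPS-oxy)-13,14,15,16-tetranorlabdan-12-al | C[C@]12O[C@@H]2C[C@H]3[C@@](C)(CO[Si](C)(C)C(C)(C)C)C[C@H](O[Si](C(C)C)(C(C)C)C(C)C)C[C@]3(C)[C@H]1CC=O | intermediate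
32 | 7α,8α-epoxy-19-(TBS-oxy)-2α-(TIPS-oxy)-13,14,15,16-tetranorlabdan-12-ol | C[C@]12O[C@@H]2C[C@H]3[C@@](C)(CO[Si](C)(C)C(C)(C)C)C[C@H](O[Si](C(C)C)(C(C)C)C(C)C)C[C@]3(C)[C@H]1CCO | intermediate
33 | 19-(TBS-oxy)-2α-(TIPS-oxy)-13,14,15,16-tetranorlabd-8(17)-ene-7α,12-diol | C=C1[C@H](O)C[C@H]2[C@@](C)(CO[Si](C)(C)C(C)(C)C)C[C@H](O[Si](C(C)C)(C(C)C)C(C)C)C[C@]2(C)[C@H]1CCO | intermediate
34 | 12-iodo-19-(TBS-oxy)-2α-(TIPS-oxy)-13,14,15,16-tetranorlabd-8(17)-en-7α-ol | C=C1[C@H](O)C[C@H]2[C@@](C)(CO[Si](C)(C)C(C)(C)C)C[C@H](O[Si](C(C)C)(C(C)C)C(C)C)C[C@]2(C)[C@H]1CCI | intermediate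
35 | 12-iodo-7α-(TES-oxy)-19-(TBS-oxy)-2α-(TIPS-oxy)-13,14,15,16-tetranorlabd-8(17)-ene | C=C1[C@H](O[Si](CC)(CC)CC)C[C@H]2[C@@](C)(CO[Si](C)(C)C(C)(C)C)C[C@H](O[Si](C(C)C)(C(C)C)C(C)C)C[C@]2(C)[C@H]1CCI | intermediate
36 | but-2-yn-1-ol | CC#CCO | starting material
37 | sodium cyclic alkoxy(alkenyl)aluminate from 36 (Al on C3, cis to CH2O) | CC1=CCO[Al-]1(OCCOC)OCCOC.[Na+] | intermediate
38 | (Z)-3-iodobut-2-en-1-ol | C/C(I)=C/CO | intermediate
39 | (Z)-tert-butyl[(3-iodobut-2-en-1-yl)oxy]dimethylsilane | C/C(I)=C/CO[Si](C)(C)C(C)(C)C | intermediate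
40 | C12 alkylzinc iodide from 35 | C=C1[C@H](O[Si](CC)(CC)CC)C[C@H]2[C@@](C)(CO[Si](C)(C)C(C)(C)C)C[C@H](O[Si](C(C)C)(C(C)C)C(C)C)C[C@]2(C)[C@H]1CC[Zn]I | intermediate
41 | (13Z)-15,19-bis(TBS-oxy)-7α-(TES-oxy)-2α-(TIPS-oxy)labda-8(17),13-diene | C=C1[C@H](O[Si](CC)(CC)CC)C[C@H]2[C@@](C)(CO[Si](C)(C)C(C)(C)C)C[C@H](O[Si](C(C)C)(C(C)C)C(C)C)C[C@]2(C)[C@H]1CC/C(C)=C\CO[Si](C)(C)C(C)(C)C | intermediate
42 | (13Z)-2α-(TIPS-oxy)labda-8(17),13-diene-7α,15,19-triol | C=C1[C@H](O)C[C@H]2[C@@](C)(CO)C[C@H](O[Si](C(C)C)(C(C)C)C(C)C)C[C@]2(C)[C@H]1CC/C(C)=C\CO | intermediate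
43 | (13Z)-2α-(TIPS-oxy)labda-8(17),13-diene-7α,15,19-triyl triacetate | C=C1[C@H](OC(C)=O)C[C@H]2[C@@](C)(COC(C)=O)C[C@H](O[Si](C(C)C)(C(C)C)C(C)C)C[C@]2(C)[C@H]1CC/C(C)=C\COC(C)=O | intermediate
44 | (13Z)-2α-hydroxylabda-8(17),13-diene-7α,15,19-triyl triacetate (CNP0139627.2) | C=C1[C@H](OC(C)=O)C[C@H]2[C@@](C)(COC(C)=O)C[C@H](O)C[C@]2(C)[C@H]1CC/C(C)=C\COC(C)=O | target

**Step count**
Total: 33 steps. Longest linear sequence: 30 steps (steps 1, 3–27 and 30–33); steps 2, 28 and 29 prepare the two coupling partners.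

**Steps most likely to fail**

1. Step 7 (carbonylative [5+1]). The catalyst may be held as an unreactive chelate of the electron-poor alkene and the ester carbonyl, oxidative addition may take the C5–C10 bond, or the ring may open without CO uptake. The fallback sets out from 9 and comes back at 10. It replaces the catalytic rhodium cycle by stoichiometric photochemical iron carbonyl cyclocarbonylation (Fe(CO)5, hν through Pyrex, CO 1 atm, 2-propanol, rt). Photogenerated zerovalent iron tetracarbonyl binds the alkene, inserts into the less substituted cyclopropane bond to a ferracycle, takes up CO and releases the cyclohexenone. This is known chemistry for alkenyl cyclopropanes, and it makes no new compound (none F0).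

2. Step 9 (reductive methylation). Proton transfer to the ester enolate may occur before methylation, the ester may be over-reduced, or protonation at C5 may give the cis fusion. The fallback sets out from 11 and comes back at 13, and separates the two events. Conjugate reduction with Mg in MeOH at rt should give the saturated ester methyl 9α-(TBS-oxy)-2,2-ethylenedioxy-10β-methyl-5α-decalin-4-carboxylate F1 (C4 epimers), whose ring fusion can be checked and purified. Its enolate (LiN(iPr)2, THF/DMPU, −78 °C) is then methylated with MeI from the equatorial α face, giving 13.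

3. Step 17 (oxidative transposition). The hindered tertiary carbinol may dehydrate to trienes, lose the allyl group oxidatively, or suffer ketal cleavage by the acidic chromium reagent. The fallback sets out from 22 and comes back at 23, and separates transposition from oxidation. Ph3SiOReO3 (cat., Et2O, 0 °C) equilibrates the tertiary allylic alcohol to the transposed secondary alcohol 19-(TBS-oxy)-2,2-ethylenedioxy-14,15,16-trinorlabda-8,12-dien-7-ol F2 (C7 epimers), which is favoured by its tetrasubstituted alkene. Oxidation with MnO2 or Dess–Martin periodinane then gives 23.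

Further compounds
F0 | step 7 | none | none
F1 | step 9 | methyl 9α-(TBS-oxy)-2,2-ethylenedioxy-10β-methyl-5α-decalin-4-carboxylate (C4 epimers) | C1CC[C@H]2C(C(=O)OC)CC3(OCCO3)C[C@]2(C)[C@@H]1O[Si](C)(C)C(C)(C)C
F2 | step 17 | 19-(TBS-oxy)-2,2-ethylenedioxy-14,15,16-trinorlabda-8,12-dien-7-ol (C7 epimers) | CC=1C(O)C[C@H]2[C@@](C)(CO[Si](C)(C)C(C)(C)C)CC3(OCCO3)C[C@]2(C)C=1CC=C
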